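**Remark on the chemistry (assumption):** compounds 1, 2, 4, 6, 8, 11, 14 (as a THF solution), 17 and 24 are taken as purchased. Ring A is numbered C1 (carboxyl carbon) to C6 (ether carbon), ring B C1' (ether carbon) to C6' (chain-bearing carbon).

## Analysis of the target

The target 25 is a diaryl ether of two tetrasubstituted benzene rings. Ring A is a benzoic acid with methoxy on C2, an (S)-1-acetoxy-3-methylbutyl chain on C3 and the ether oxygen on C6. Ring B has the ether oxygen on C1', a free hydroxyl on C2', a methyl on C4' and an (E)-3-oxobut-1-enyl chain on C6'. The benzylic acetoxy carbon on C3 is the only stereocentre, so only absolute configuration has to be controlled. It sits ortho to the methoxy group and para to the ether oxygen, so strong acid could ionise its C–O bond and racemise it. The other sensitive groups are the secondary acetate (base, nucleophiles), the E-enone (a Michael acceptor), the free phenol and the free acid; the carboxyl carbon is flanked by two ortho substituents, so an ester there cannot be cleaved by attack at the carbonyl. The main difficulty is the ether oxygen, which is flanked on ring A by the carboxyl group and on ring B by both the hydroxyl and the side chain, the worst case for an Ullmann or SNAr coupling. The strategy rests on the pattern of ring B: C1' lies between C2' (hydroxyl) and C6' (chain), with the methyl on C4'. Read as an open chain, C1'–C2'(O)–C3'–C4'(CH3) is an aryloxymethyl prop-1-ynyl ketone and C5'–C6' is the methyl and carbonyl carbon of a methyl ketone carrying a masked formyl group, so ring B can be grown on an oxygen that already sits on ring A.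

## Retrosynthetic reasoning

**Enone (25 to 23 and 24).** The side chain on C6' is cut at its C=C bond. The stabilised ylide 24 and aldehyde 23 should give the E-alkene, and doing this last keeps the enone away from every enolate, amine and phosphine used earlier. The forward step only has to tolerate a free phenol, a free acid and the acetate.

**Aldehyde (23 to 22).** The formyl group is carried as its dimethyl acetal. This group is inert to the anionic ring-forming step and is released by acid too weak to ionise the benzylic acetate.

**Ring B (22 to 16 and 17; bonds C4'–C5' and C1'–C6').** Ring B is opened to the ynone acid 16 and the methyl ketone 17. Cutting here, and not at either C–O bond of the ether, means the doubly flanked diaryl ether is never made by a coupling; it begins as the alkyl aryl ether of 16. Ring B then needs no protecting group, because its hydroxyl comes from the ynone carbonyl and the arene forms by dehydration without an oxidant. Compound 17 supplies C5', C6' and the latent aldehyde in one purchased piece. The forward reaction must add the methyl-side enolate of 17 to the methyl-bearing alkyne carbon, close the ring from C1' onto the C6' carbonyl and dehydrate, all without touching ring A. For that reason 16 is used as its carboxylate, since an ester at C1 would invite a five-membered Dieckmann closure from the C1' enolate. The acetate is already in place because the side-chain hydroxyl could not be acetylated selectively once the ring B phenol exists.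

**Ynone (16 to 13 and 14; bond C2'–C3').** The alkynyl ketone is the most fragile group before the key step, because phosphines, amines and carbonate bases all attack or enolise it. It is therefore made last, by acyl substitution of the N-methoxy-N-methylamide 13 with the alkynyl Grignard reagent 14. Ester cleavage and both phenol alkylations are then finished before any ynone exists. The other order, alkylating a phenol with a preformed halomethyl ynone and then removing the ester with a phosphine-ligated zerovalent palladium catalyst, was judged less safe for that reason.

**Acid (13 to 12).** Because the carboxyl carbon is shielded on both sides, the ester is cleaved at the oxygen–allyl bond with zerovalent palladium under neutral conditions that keep the acetate.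

**Acetate and stereocentre (12 to 10 and 11; 10 to 9).** The stereocentre is set by enantioselective reduction of the aryl ketone 9, and the alcohol 10 is acetylated with 11 at once. A ketone at C3 is also the natural product of the aromatic substitution that builds ring A.

**Ether groups (9 to 7 and 8; 7 to 5 and 6).** The two hydroxyls of 5 differ. The one on C2 is hydrogen-bonded to the ketone and flanked on both sides; the one on C6 is para to the ketone, more acidic and more exposed. The C6 hydroxyl is alkylated first with 6, which brings C1' and the amide, and the chelated C2 hydroxyl is then methylated with 8.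

**Ketone (5 to 3 and 4; bond C3–acyl).** The acyl group is introduced by Friedel–Crafts acylation of the symmetrical ester 3. In 3 the two open positions ortho and para to the hydroxyls are equivalent, so only one ketone can form. Had one hydroxyl been methylated beforehand, the position para to the hydroxyl and the position para to the methoxy group would compete.

**Ester (3 to 1 and 2).** The acid 1 is allylated on the carboxylate with 2.

## Alternatives that were turned down

**Alternative 1:** Ring A is cut at C1–C2 and C3–C4 and assembled from the 2-pyrone A2 and the (S)-1-methoxyalkyne A3. A2 carries the allyl ester on pyrone C3 and ring B as an aryloxy group on C4. Heating the two should give an inverse-demand [4+2] cycloaddition, and loss of carbon dioxide A4 from the bicyclic lactone would give the benzoate A1.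
- For it: the regiochemistry is matched, since the nucleophilic alkyne carbon (the one bearing the side chain) meets the electrophilic pyrone terminus and the methoxy carbon ends next to the ester. The stereocentre comes from a small propargylic alcohol, where asymmetric methods are very reliable; on this point it is stronger than the chosen route, which reduces a hindered, electron-rich aryl ketone. The aryl–oxygen bond is made by addition–elimination on a pyrone, not by a hindered coupling.
- Against it: A3 is a heat-sensitive ynol ether with a bulky branch next to the reacting carbon, and the aryloxy donor on A2 lowers the reactivity of the diene, so forcing conditions are likely. Ring B must be made separately as a fully substituted phenol with two protecting groups. After A1 five more steps follow: desilylation, acetylation, removal of two allyl groups, hydrolysis of a dioxolane (which needs stronger acid than a dimethyl acetal and so threatens the benzylic acetate) and olefination.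
- Comparison: the chosen route is linear where this one is convergent, but it needs no ring B synthesis and no ring B protecting group, and the phenol appears free.

**Alternative 2:** Ring A is cut at C2–C3 and C4–C5. The silyl ketene acetal diene A6, which carries ring B as an enol ether, would add to the terminal ynone A7 in a Diels–Alder reaction; loss of allyl alcohol A8 and of the silyl group would aromatise the adduct to the salicylate A5.
- For it: the polarisation of both partners is strong and matched (the CH2 terminus of A6 to the alkyne CH of A7). The ketone for the asymmetric reduction arrives with the ring, so stereocontrol is the same as in the chosen route. Ring A regiochemistry does not depend on telling two phenols apart, which is a point where it is stronger than steps 3 and 4 of the chosen route.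
- Against it: A6 is a hydrolytically labile diene that has to be made from a hindered aryloxy alkylidene malonate, and ring B again needs its own multistep synthesis with two protecting groups. After A5 six steps remain: methylation of a chelated phenol, reduction, acetylation, double deallylation, dioxolane hydrolysis and olefination.
- Comparison: the chosen route distinguishes the two phenols by their hydrogen bonding, which is a well-established effect, and reaches the target in fewer operations overall.

**Alternative 3:** Ring A is cut at C6–O and C1–carboxyl. A fluoride source would release the aryne from the silyl triflate A10; the potassium salt of the ring B phenol A11 would add at C6, and the resulting C1 anion would be trapped by carbon dioxide A4 to give A9.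
- For it: it is the most convergent plan, it forms the hindered ether and the carboxyl bond in one operation, and the methoxy group polarises the aryne so that the nucleophile enters meta to it and the anion develops next to it, as required. Only three steps follow A9 (deallylation, acetal hydrolysis, olefination), which is shorter after the union than the chosen route.
- Against it: A10 is a pentasubstituted benzene with the stereocentre already in place and needs a long preparation. The doubly ortho-substituted phenoxide of A11 is hindered and is reversibly captured by A4 as a carbonate. The aryl anion can be protonated before it is carboxylated, the allyl ether can intercept the aryne, and fluoride threatens the acetate. Three-component aryne couplings are far better established with nitrogen nucleophiles than with phenoxides.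
- Comparison: the risk is concentrated in one step with two expensive partners. In the chosen route the risky step uses one simple intermediate and one purchased ketone, and it has a stepwise remedy with a neutral donor.

Key step: step 9

## Route

**Step 1**
Reactants: 1 2,6-dihydroxybenzoic acid; 2 allyl bromide
Product: 3 allyl 2,6-dihydroxybenzoate
Conditions: KHCO3 (1.1 equiv), DMF, rt
Reagents that add atoms: allyl bromide, C=CCBr
Why: Carboxylate O-alkylation (SN2); hydrogencarbonate deprotonates only the strongly acidic carboxyl group, so the two hydrogen-bonded phenols are not allylated, and the allyl ester is chosen because it is later cleaved at the oxygen–allyl bond.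

**Step 2**
Reactants: 3 allyl 2,6-dihydroxybenzoate; 4 3-methylbutanoyl chloride
Product: 5 allyl 2,6-dihydroxy-3-(3-methylbutanoyl)benzoate
Conditions: AlCl3 (3 equiv), CH2Cl2/MeNO2, 0 °C → rt; aq. HCl
Reagents that add atoms: 3-methylbutanoyl chloride, CC(C)CC(=O)Cl
Why: Friedel–Crafts acylation of a resorcinol-type ring; C3 and C5 are each ortho to one hydroxyl and para to the other and are equivalent by symmetry, C4 is meta to both, so a single ketone is expected and the new acyl group deactivates the ring against a second acylation; the primary allyl ester offers no stabilised cation and should behave like a methyl ester toward the Lewis acid at this temperature.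

**Step 3**
Reactants: 5 allyl 2,6-dihydroxy-3-(3-methylbutanoyl)benzoate; 6 2-chloro-N-methoxy-N-methylacetamide
Product: 7 allyl 2-hydroxy-6-{2-[methoxy(methyl)amino]-2-oxoethoxy}-3-(3-methylbutanoyl)benzoate
Conditions: K2CO3 (1.05 equiv), NaI (cat.), acetone, 50 °C
Reagents that add atoms: 2-chloro-N-methoxy-N-methylacetamide, CON(C)C(=O)CCl
Why: Williamson ether synthesis under substrate control; the C2 hydroxyl is locked in a six-membered hydrogen bond to the ketone and flanked by two carbonyl substituents, whereas the C6 hydroxyl is para to the ketone and more acidic, so the monophenoxide should form and react at C6–O as the 4-hydroxyl of 2,4-dihydroxyaryl ketones does; the amide brings C1' and a masked ynone.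

**Step 4**
Reactants: 7 allyl 2-hydroxy-6-{2-[methoxy(methyl)amino]-2-oxoethoxy}-3-(3-methylbutanoyl)benzoate; 8 iodomethane
Product: 9 allyl 2-methoxy-6-{2-[methoxy(methyl)amino]-2-oxoethoxy}-3-(3-methylbutanoyl)benzoate
Conditions: MeI (3 equiv), K2CO3, DMF, 40 °C
Reagents that add atoms: iodomethane, CI
Why: O-Methylation (Williamson) of the remaining chelated phenol in a dipolar aprotic solvent; it is the only acidic site left, since carbonate does not enolise the aryl ketone or the aryloxyacetamide, so neither C-methylation nor Dieckmann closure onto the neighbouring ester is expected.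

**Step 5**
Reactants: 9 allyl 2-methoxy-6-{2-[methoxy(methyl)amino]-2-oxoethoxy}-3-(3-methylbutanoyl)benzoate
Product: 10 allyl 3-[(1S)-1-hydroxy-3-methylbutyl]-2-methoxy-6-{2-[methoxy(methyl)amino]-2-oxoethoxy}benzoate
Conditions: RuCl[(S,S)-TsDPEN](p-cymene) (2 mol %), HCO2H/Et3N (5:2), DMF, 30 °C
Reagents that add atoms: none
Why: Noyori-type asymmetric transfer hydrogenation of an aryl alkyl ketone; in the six-membered hydride/proton transfer transition state the aryl ring lies under the η6-arene, so the (S,S)-catalyst should deliver hydride to the face that gives the (S)-carbinol (CIP order O > aryl > CH2, as in 1-arylethanols); the metal hydride is selective for C=O and leaves the allyl alkene, the esters and the N–O bond alone.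

**Step 6**
Reactants: 10 allyl 3-[(1S)-1-hydroxy-3-methylbutyl]-2-methoxy-6-{2-[methoxy(methyl)amino]-2-oxoethoxy}benzoate; 11 acetic anhydride
Product: 12 allyl 3-[(1S)-1-acetoxy-3-methylbutyl]-2-methoxy-6-{2-[methoxy(methyl)amino]-2-oxoethoxy}benzoate
Conditions: Ac2O, Et3N, DMAP (cat.), CH2Cl2, 0 °C
Reagents that add atoms: acetic anhydride, CC(=O)OC(C)=O
Why: Nucleophile-catalysed O-acylation of the secondary alcohol; the C–O bond of the stereocentre is not broken, so the S configuration is retained, and the acetate is installed now because no phenol is present to compete.

**Step 7**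
Reactants: 12 allyl 3-[(1S)-1-acetoxy-3-methylbutyl]-2-methoxy-6-{2-[methoxy(methyl)amino]-2-oxoethoxy}benzoate
Product: 13 3-[(1S)-1-acetoxy-3-methylbutyl]-2-methoxy-6-{2-[methoxy(methyl)amino]-2-oxoethoxy}benzoic acid
Conditions: Pd(PPh3)4 (3 mol %), morpholine (3 equiv), THF, rt; cold aq. citric acid
Reagents that add atoms: none
Why: Tsuji–Trost-type deallylation; zerovalent palladium ionises the oxygen–allyl bond and morpholine traps the π-allyl complex, so the shielded carboxyl carbon is never attacked; the secondary acetate, the amide and the benzylic C–O bond should be inert under these neutral conditions, and no ynone is yet present to meet phosphine or amine.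

**Step 8**
Reactants: 13 3-[(1S)-1-acetoxy-3-methylbutyl]-2-methoxy-6-{2-[methoxy(methyl)amino]-2-oxoethoxy}benzoic acid; 14 prop-1-yn-1-ylmagnesium bromide
Product: 16 3-[(1S)-1-acetoxy-3-methylbutyl]-2-methoxy-6-[(2-oxopent-3-yn-1-yl)oxy]benzoic acid, via bromomagnesium hemiaminal adduct 15 (not isolated)
Conditions: CH3C≡CMgBr (2.4 equiv), THF, −40 → −10 °C; inverse quench into cold 1 M HCl
Reagents that add atoms: prop-1-yn-1-ylmagnesium bromide, CC#C[Mg]Br
Why: Weinreb ketone synthesis; the first equivalent of 14 deprotonates the acid and the second adds to the N-methoxy-N-methylamide to give the chelated adduct 15, which does not collapse to the ynone until the acidic quench, so neither over-addition nor conjugate addition can occur; alkynyl Grignard reagents are slow toward a secondary acetate and a hindered magnesium carboxylate at this temperature, and quenching into acid keeps the released N,O-dimethylhydroxylamine protonated and away from the ynone.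

**Step 9**
Reactants: 16 3-[(1S)-1-acetoxy-3-methylbutyl]-2-methoxy-6-[(2-oxopent-3-yn-1-yl)oxy]benzoic acid; 17 1,1-dimethoxypropan-2-one
Product: 22 3-[(1S)-1-acetoxy-3-methylbutyl]-6-[2-(dimethoxymethyl)-6-hydroxy-4-methylphenoxy]-2-methoxybenzoic acid, via potassium carboxylate 18 (not isolated), via potassium enolate 19 (not isolated), via Michael adduct 20 (not isolated), via cyclic aldol 21 (not isolated)
Conditions: (a) 17 (1.5 equiv), KN(SiMe3)2 (1.4 equiv), THF, −78 °C; (b) 16, KN(SiMe3)2 (1.0 equiv), THF, −78 °C, then add (b) to (a), −78 → 0 °C; AcOH, then pH 4 buffer, 0 °C
Reagents that add atoms: 1,1-dimethoxypropan-2-one, CC(=O)C(OC)OC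
Why: The amide base removes a methyl proton of 17 under kinetic control (the dialkoxy methine is hindered and its enolate would be destabilised by two adjacent oxygen lone pairs), and enolate 19 adds through carbon to the methyl-bearing alkyne carbon of carboxylate 18 (Michael addition, bond C4'–C5'); protonation of the allenolate gives enedione 20, whose C3'=C4' geometry equilibrates through the C5' dienolate. Enolisation at the aryloxy-bearing C1' and aldol attack on the acetal-activated C6' ketone then closes ring B in a 6-(enolendo)-exo-trig mode (bond C1'–C6') to give 21, and E1cB loss of hydroxide followed by a proton shift from C5' delivers the phenoxide, so no oxidant is needed and aromatisation pulls every earlier equilibrium forward. The closest known reaction type is the Michael addition–aldol condensation benzannulation of alkynyl ketones with ketone enolates, a Robinson-type annulation one oxidation level higher. No stereocentre is created, since C1' and C6' of 21 become sp2 and the benzylic acetoxy carbon is remote from every carbanion. The step needs conjugate addition to outrun proton transfer from the acidic C1' methylene; this is served by keeping 17 in slight excess over the base so that no free amide meets the ynone, by the potassium counter-ion, and by adding 18 to 19 at −78 °C. It also needs a single mode of closure: the other six-membered aldol (acetal carbon onto C2') would require the unfavourable methine enolate and gives a quaternary adduct that can only revert, while five-membered attack of C1' on the ring A carboxyl is shut off because that group is a carboxylate. One equivalent of base is held by the carboxylate and the other ends on the new phenoxide, which also takes up the hydroxide released, so the acetate meets only weakly basic species below 0 °C.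

**Step 10**
Reactants: 22 3-[(1S)-1-acetoxy-3-methylbutyl]-6-[2-(dimethoxymethyl)-6-hydroxy-4-methylphenoxy]-2-methoxybenzoic acid
Product: 23 3-[(1S)-1-acetoxy-3-methylbutyl]-6-(2-formyl-6-hydroxy-4-methylphenoxy)-2-methoxybenzoic acid
Conditions: pyridinium p-toluenesulfonate (cat.), acetone/H2O (10:1), rt
Reagents that add atoms: water, O
Why: Acid-catalysed acetal hydrolysis through an aryl-stabilised oxocarbenium ion; the aryl dimethyl acetal reacts at an acidity far below that needed to ionise the benzylic acetate, so the stereocentre and the ester should be untouched, and any acetal already lost during the cold work-up of step 9 simply converges on 23 here.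

**Step 11**
Reactants: 23 3-[(1S)-1-acetoxy-3-methylbutyl]-6-(2-formyl-6-hydroxy-4-methylphenoxy)-2-methoxybenzoic acid; 24 1-(triphenylphosphoranylidene)propan-2-one
Product: 25 3-[(1S)-1-acetoxy-3-methylbutyl]-6-{2-hydroxy-4-methyl-6-[(1E)-3-oxobut-1-en-1-yl]phenoxy}-2-methoxybenzoic acid
Conditions: 24 (1.5 equiv), i-Pr2NEt (1.1 equiv), THF, 50 °C; cold dilute aq. HCl
Reagents that add atoms: 1-(triphenylphosphoranylidene)propan-2-one, CC(=O)C=P(c1ccccc1)(c1ccccc1)c1ccccc1
Why: Wittig olefination with a carbonyl-stabilised ylide, whose reversible, late transition state leads to the E-enone; the amine holds the carboxylic acid as its ammonium salt so that the ylide is not consumed by protonation, and the weakly basic ylide leaves the acetate and the phenol alone.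

## Compound list

1 | 2,6-dihydroxybenzoic acid | O=C(O)c1c(O)cccc1O | starting material
2 | allyl bromide (3-bromoprop-1-ene) | C=CCBr | starting material
3 | allyl 2,6-dihydroxybenzoate | C=CCOC(=O)c1c(O)cccc1O | intermediate
4 | 3-methylbutanoyl chloride | CC(C)CC(=O)Cl | starting material
5 | allyl 2,6-dihydroxy-3-(3-methylbutanoyl)benzoate | C=CCOC(=O)c1c(O)ccc(C(=O)CC(C)C)c1O | intermediate
6 | 2-chloro-N-methoxy-N-methylacetamide | CON(C)C(=O)CCl | starting material
7 | allyl 2-hydroxy-6-{2-[methoxy(methyl)amino]-2-oxoethoxy}-3-(3-methylbutanoyl)benzoate | C=CCOC(=O)c1c(OCC(=O)N(C)OC)ccc(C(=O)CC(C)C)c1O | intermediate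
8 | iodomethane | CI | starting material
9 | allyl 2-methoxy-6-{2-[methoxy(methyl)amino]-2-oxoethoxy}-3-(3-methylbutanoyl)benzoate | C=CCOC(=O)c1c(OCC(=O)N(C)OC)ccc(C(=O)CC(C)C)c1OC | intermediate
10 | allyl 3-[(1S)-1-hydroxy-3-methylbutyl]-2-methoxy-6-{2-[methoxy(methyl)amino]-2-oxoethoxy}benzoate | COc1c([C@H](CC(C)C)O)ccc(OCC(=O)N(C)OC)c1C(=O)OCC=C | intermediate
11 | acetic anhydride | CC(=O)OC(C)=O | starting material
12 | allyl 3-[(1S)-1-acetoxy-3-methylbutyl]-2-methoxy-6-{2-[methoxy(methyl)amino]-2-oxoethoxy}benzoate | COc1c([C@H](CC(C)C)OC(C)=O)ccc(OCC(=O)N(C)OC)c1C(=O)OCC=C | intermediate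
13 | 3-[(1S)-1-acetoxy-3-methylbutyl]-2-methoxy-6-{2-[methoxy(methyl)amino]-2-oxoethoxy}benzoic acid | COc1c([C@H](CC(C)C)OC(C)=O)ccc(OCC(=O)N(C)OC)c1C(=O)O | intermediate
14 | prop-1-yn-1-ylmagnesium bromide | CC#C[Mg]Br | starting material
15 | bromomagnesium salt of the hemiaminal alkoxide formed by addition of 14 to the amide carbonyl of 13, carboxylate also as its bromomagnesium salt (hemiaminal carbon not defined) | COc1c([C@H](CC(C)C)OC(C)=O)ccc(OCC(O[Mg]Br)(C#CC)N(C)OC)c1C(=O)O[Mg]Br | intermediate
16 | 3-[(1S)-1-acetoxy-3-methylbutyl]-2-methoxy-6-[(2-oxopent-3-yn-1-yl)oxy]benzoic acid | COc1c([C@H](CC(C)C)OC(C)=O)ccc(OCC(=O)C#CC)c1C(=O)O | intermediate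
17 | 1,1-dimethoxypropan-2-one | CC(=O)C(OC)OC | starting material
18 | potassium 3-[(1S)-1-acetoxy-3-methylbutyl]-2-methoxy-6-[(2-oxopent-3-yn-1-yl)oxy]benzoate | COc1c([C@H](CC(C)C)OC(C)=O)ccc(OCC(=O)C#CC)c1C(=O)[O-].[K+] | intermediate
19 | potassium 3,3-dimethoxyprop-1-en-2-olate | C=C([O-])C(OC)OC.[K+] | intermediate
20 | potassium 3-[(1S)-1-acetoxy-3-methylbutyl]-6-{[(3Z)-7,7-dimethoxy-4-methyl-2,6-dioxohept-3-en-1-yl]oxy}-2-methoxybenzoate (drawn with the carbon acids protonated) | COc1c([C@H](CC(C)C)OC(C)=O)ccc(OCC(=O)/C=C(/C)CC(=O)C(OC)OC)c1C(=O)[O-].[K+] | intermediate
21 | potassium 3-[(1S)-1-acetoxy-3-methylbutyl]-6-{[6-(dimethoxymethyl)-6-hydroxy-4-methyl-2-oxocyclohex-3-en-1-yl]oxy}-2-methoxybenzoate (ring centres transient, not defined) | COc1c([C@H](CC(C)C)OC(C)=O)ccc(OC2C(=O)C=C(C)CC2(O)C(OC)OC)c1C(=O)[O-].[K+] | intermediate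
22 | 3-[(1S)-1-acetoxy-3-methylbutyl]-6-[2-(dimethoxymethyl)-6-hydroxy-4-methylphenoxy]-2-methoxybenzoic acid | COc1c([C@H](CC(C)C)OC(C)=O)ccc(Oc2c(O)cc(C)cc2C(OC)OC)c1C(=O)O | intermediate
23 | 3-[(1S)-1-acetoxy-3-methylbutyl]-6-(2-formyl-6-hydroxy-4-methylphenoxy)-2-methoxybenzoic acid | COc1c([C@H](CC(C)C)OC(C)=O)ccc(Oc2c(O)cc(C)cc2C=O)c1C(=O)O | intermediate
24 | 1-(triphenylphosphoranylidene)propan-2-one | CC(=O)C=P(c1ccccc1)(c1ccccc1)c1ccccc1 | starting material
25 | 3-[(1S)-1-acetoxy-3-methylbutyl]-6-{2-hydroxy-4-methyl-6-[(1E)-3-oxobut-1-en-1-yl]phenoxy}-2-methoxybenzoic acid (CNP0281268.1) | COc1c([C@H](CC(C)C)OC(C)=O)ccc(Oc2c(O)cc(C)cc2/C=C/C(C)=O)c1C(=O)O | target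

## Step count and least certain steps

Total step count: 11. Longest linear sequence: 11 steps (1 to 25); every other component is purchased.

**Step 9 (key step).** The most likely failure is proton transfer from the C1' methylene (or the propargylic methyl) of the ynone to the donor enolate, faster than conjugate addition, after which the ynone enolate condenses with itself. A second risk is acyl transfer from the secondary acetate to surplus enolate on warming. The fallback sets out from 16 and 17 and comes back at 22, and it replaces the basic enolate by a neutral enamine so that the proton transfer cannot occur. Ketone 17 is condensed with pyrrolidine (4 Å sieves, Et2O) to the less substituted enamine 1-(3,3-dimethoxyprop-1-en-2-yl)pyrrolidine F1. Acid 16, neutralised with one equivalent of i-Pr2NEt, is treated with F1 in MeCN at rt. Conjugate addition of the enamine carbon to the ynone (the first stage of a Stork enamine alkylation, as in the Bohlmann–Rahtz sequence) should give the push–pull dienaminone 3-[(1S)-1-acetoxy-3-methylbutyl]-6-{[7,7-dimethoxy-4-methyl-2-oxo-6-(pyrrolidin-1-yl)hepta-3,5-dien-1-yl]oxy}-2-methoxybenzoic acid F2. Brief warming of F2 with AcOH in toluene should then close C1'–C6' by Mannich-type attack of the C1' enol on the iminium carbon and expel the amine to give 22.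

**Step 8.** The likely failure is competing addition of the alkynyl Grignard reagent to the acetate carbonyl (loss of the acetyl group), or stalled conversion because the magnesium carboxylate precipitates. The fallback sets out from 10 and comes back at 16, and it moves the acyl substitution to a stage where no acetate exists. Ester 10 is deallylated as in step 7 to 3-[(1S)-1-hydroxy-3-methylbutyl]-2-methoxy-6-{2-[methoxy(methyl)amino]-2-oxoethoxy}benzoic acid F3. F3 is treated with 14 (3.5 equiv, to cover alkoxide, carboxylate and amide) to give 3-[(1S)-1-hydroxy-3-methylbutyl]-2-methoxy-6-[(2-oxopent-3-yn-1-yl)oxy]benzoic acid F4. F4 is then acetylated with 11 (pyridine, 0 °C; the aqueous work-up hydrolyses any mixed anhydride) to give 16.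

**Step 2.** The likely failure is loss or transfer of the allyl group under the Lewis acid (alkyl–oxygen cleavage of the chelated ester, or C-allylation of the ring) in competition with acylation. The fallback sets out from 3 and comes back at 5, and it avoids Lewis acids. Ester 3 is O-acylated with 4 (1 equiv, Et3N, CH2Cl2, 0 °C) to allyl 2-hydroxy-6-[(3-methylbutanoyl)oxy]benzoate F5. F5 is irradiated (254 nm, MeCN, rt) in a photo-Fries rearrangement. Recombination of the radical pair at the position ortho or para to the acyloxy oxygen gives 5 in either case, because the two positions become the same carbon once both hydroxyls are free.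

**Step 3.** The likely failure is alkylation at the chelated hydroxyl, or at both hydroxyls, through equilibration of the two phenoxides. The fallback sets out from 5 and comes back at 7, and it masks the chelated hydroxyl. Compound 5 is treated with BF3·OEt2 (CH2Cl2, rt) to give the difluoroboron chelate of 5 (boron bridging the C2 oxygen and the ketone oxygen) F6. F6 is alkylated with 6 (K2CO3, NaI, MeCN, rt) at its only free hydroxyl to give the difluoroboron chelate of 7 F7. The boron is then removed (aq. MeOH, NaOAc, 50 °C) to give 7.

**Step 5.** The likely failure is poor facial selectivity or stalled conversion, because the ketone is electron-rich and ortho-substituted. The fallback sets out from 9 and comes back at 10, and it replaces catalytic hydrogen transfer by a stoichiometric chiral borane whose selectivity rests on steric size and not on an arene contact. Ketone 9 is reduced with (−)-B-chlorodiisopinocampheylborane, (−)-Ipc2BCl (THF, −25 °C → rt; diethanolamine work-up), which reduces aryl alkyl ketones to (S)-carbinols through a boat-like six-membered transition state. This fallback makes no new compound (F0).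

## Further compounds

F1 | step 9 | 1-(3,3-dimethoxyprop-1-en-2-yl)pyrrolidine | C=C(N1CCCC1)C(OC)OC
F2 | step 9 | 3-[(1S)-1-acetoxy-3-methylbutyl]-6-{[7,7-dimethoxy-4-methyl-2-oxo-6-(pyrrolidin-1-yl)hepta-3,5-dien-1-yl]oxy}-2-methoxybenzoic acid (alkene geometry not fixed) | COc1c([C@H](CC(C)C)OC(C)=O)ccc(OCC(=O)C=C(C)C=C(N2CCCC2)C(OC)OC)c1C(=O)O
F3 | step 8 | 3-[(1S)-1-hydroxy-3-methylbutyl]-2-methoxy-6-{2-[methoxy(methyl)amino]-2-oxoethoxy}benzoic acid | COc1c([C@H](CC(C)C)O)ccc(OCC(=O)N(C)OC)c1C(=O)O
F4 | step 8 | 3-[(1S)-1-hydroxy-3-methylbutyl]-2-methoxy-6-[(2-oxopent-3-yn-1-yl)oxy]benzoic acid | COc1c([C@H](CC(C)C)O)ccc(OCC(=O)C#CC)c1C(=O)O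
F5 | step 2 | allyl 2-hydroxy-6-[(3-methylbutanoyl)oxy]benzoate | C=CCOC(=O)c1c(O)cccc1OC(=O)CC(C)C
F6 | step 3 | difluoroboron chelate of allyl 2,6-dihydroxy-3-(3-methylbutanoyl)benzoate (boron on the C2 oxygen and the ketone oxygen) | C=CCOC(=O)c1c(O)ccc2c1O[B-](F)(F)[O+]=C2CC(C)C
F7 | step 3 | difluoroboron chelate of allyl 2-hydroxy-6-{2-[methoxy(methyl)amino]-2-oxoethoxy}-3-(3-methylbutanoyl)benzoate | C=CCOC(=O)c1c(OCC(=O)N(C)OC)ccc2c1O[B-](F)(F)[O+]=C2CC(C)C
F0 | step 5 | none | none
A1 | alternative 1 | allyl (S)-6-[2-allyloxy-6-(1,3-dioxolan-2-yl)-4-methylphenoxy]-3-[1-(tert-butyldimethylsilyloxy)-3-methylbutyl]-2-methoxybenzoate | C=CCOC(=O)c1c(OC)c([C@H](CC(C)C)O[Si](C)(C)C(C)(C)C)ccc1Oc1c(OCC=C)cc(C)cc1C1OCCO1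
A2 | alternative 1 | allyl 4-[2-allyloxy-6-(1,3-dioxolan-2-yl)-4-methylphenoxy]-2-oxo-2H-pyran-3-carboxylate | C=CCOC(=O)C1=C(Oc2c(OCC=C)cc(C)cc2C2OCCO2)C=COC1=O
A3 | alternative 1 | tert-butyl{[(3S)-1-methoxy-5-methylhex-1-yn-3-yl]oxy}dimethylsilane | COC#C[C@H](CC(C)C)O[Si](C)(C)C(C)(C)C
A4 | alternative 1 | carbon dioxide | O=C=O
A5 | alternative 2 | allyl 6-[2-allyloxy-6-(1,3-dioxolan-2-yl)-4-methylphenoxy]-2-hydroxy-3-(3-methylbutanoyl)benzoate | O=C(OCC=C)c1c(O)c(C(=O)CC(C)C)ccc1Oc1c(OCC=C)cc(C)cc1C1OCCO1
A6 | alternative 2 | allyl 3-[2-allyloxy-6-(1,3-dioxolan-2-yl)-4-methylphenoxy]-2-[(allyloxy)(trimethylsilyloxy)methylidene]but-3-enoate | C=C(Oc1c(OCC=C)cc(C)cc1C1OCCO1)C(C(=O)OCC=C)=C(OCC=C)O[Si](C)(C)C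
A7 | alternative 2 | 5-methylhex-1-yn-3-one | C#CC(=O)CC(C)C
A8 | alternative 2 | allyl alcohol (prop-2-en-1-ol) | C=CCO
A9 | alternative 3 | (S)-3-(1-acetoxy-3-methylbutyl)-6-[2-allyloxy-6-(1,3-dioxolan-2-yl)-4-methylphenoxy]-2-methoxybenzoic acid | O=C(O)c1c(OC)c([C@H](CC(C)C)OC(C)=O)ccc1Oc1c(OCC=C)cc(C)cc1C1OCCO1
A10 | alternative 3 | (1S)-1-[2-methoxy-4-(trifluoromethylsulfonyloxy)-3-(trimethylsilyl)phenyl]-3-methylbutyl acetate | COc1c([C@H](CC(C)C)OC(C)=O)ccc(OS(=O)(=O)C(F)(F)F)c1[Si](C)(C)C
A11 | alternative 3 | 2-allyloxy-6-(1,3-dioxolan-2-yl)-4-methylphenol | Cc1cc(OCC=C)c(O)c(C2OCCO2)c1
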